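Ring names: A = dienone ring, B = 4-hydroxyphenyl on the methide carbon, C = central benzene, D = 2,4-dihydroxyphenyl, E = 4-hydroxyphenyl on the alkyne.
Cuts: the quinone methide goes back to a triaryl carbinol (loss of water) and the carbinol to a ring B aryllithium plus a ring C/ring A ketone. Ring A of that ketone is cut at two ring bonds, CH–CH on one flank and C(O)–CH on the other, giving a 5-aroyl-2-pyrone (four ring carbons) and a ketene bis(silyl) acetal (the C–O carbon and one CH).
Enabling feature: ring A bears only its oxygen and, para to it, the methide carbon; its other four atoms are CH. As a ketone, the methide carbon activates pyrone C6 and steers the oxygen para, while the lactone bridge leaves as CO2 and one silanol leaves on aromatisation.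
Remaining cuts: methide carbon–ring C (arylzinc + coumalyl chloride), ring C–alkyne (Sonogashira) and ring C–ring D (Negishi), all on methyl 3-bromo-4-iodobenzoate, whose C–I, C2–H and C–Br positions are used in this order.
Forward order: D onto C, iodination, E-alkyne onto C, ester to silyl-protected CH2OH, pyrone onto C, ring A built, ring B added, acid unmasking with dehydration.
Stereochemistry: the target has no stereocentre and no stereogenic double bond (ring A is symmetric about the exocyclic bond); the stereocentres of the cycloadduct and of the carbinol are transient.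

Key step: step 11

Assumption: the open quinone methide drawn is taken as the form in which the target is isolated; addition of the 2-OH of ring D to the methide carbon (a 6H-benzo[c]chromene) is taken to be reversible and disfavoured.
Abbreviations: MOM = methoxymethyl; TBS = tert-butyldimethylsilyl; TMP = 2,2,6,6-tetramethylpiperidide; ArC = 3-(TBSOCH2)-6-[2,4-bis(MOMO)phenyl]-2-{[4-(MOMO)phenyl]ethynyl}phenyl (ring C carrying rings D and E).

Step 1
Reactants: 1 4-bromoresorcinol (4-bromobenzene-1,3-diol)
Product: 2 1-bromo-2,4-bis(methoxymethoxy)benzene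
Conditions: NaH, MOMCl, DMF, 0 °C to rt
Reagents that add atoms: chloromethyl methyl ether (MOMCl), COCCl
Why: Williamson-type O-alkylation of the bis-phenoxide with the reactive α-chloro ether should give a bis-acetal that survives organolithium, organozinc and amide-base steps and falls in acid.

Step 2
Reactants: 2 1-bromo-2,4-bis(methoxymethoxy)benzene; 3 methyl 3-bromo-4-iodobenzoate
Product: 6 methyl 3-bromo-4-[2,4-bis(methoxymethoxy)phenyl]benzoate, via aryllithium 4 (not isolated), via arylzinc chloride 5 (not isolated)
Conditions: 2, n-BuLi, THF, −78 °C; ZnCl2, −78 °C to rt; 3, Pd(PPh3)4 (cat.), rt to 40 °C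
Reagents that add atoms: none
Why: Bromine–lithium exchange, transmetalation and Negishi coupling, in which zerovalent palladium inserts into the C–I bond much faster than into the neighbouring C–Br bond and the arylzinc tolerates the ester.

Step 3
Reactants: 6 methyl 3-bromo-4-[2,4-bis(methoxymethoxy)phenyl]benzoate
Product: 8 methyl 3-bromo-2-iodo-4-[2,4-bis(methoxymethoxy)phenyl]benzoate, via arylmagnesium chloride 7 (not isolated)
Conditions: TMPMgCl·LiCl, THF, −20 °C; I2, −20 °C to rt
Reagents that add atoms: iodine, II
Why: Directed ortho-magnesiation, in which the hindered amide base should remove the most acidic ring proton (flanked by the coordinating ester and the acidifying bromine) and leave the less activated ring D alone; iodinolysis then fixes the third contiguous handle.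

Step 4
Reactants: 9 4-ethynylphenol
Product: 10 1-ethynyl-4-(methoxymethoxy)benzene
Conditions: NaH (one equivalent), MOMCl, THF, 0 °C to rt
Reagents that add atoms: chloromethyl methyl ether (MOMCl), COCCl
Why: Williamson-type O-alkylation of the phenoxide, with one equivalent of base leaving the far less acidic alkyne C–H untouched.

Step 5
Reactants: 8 methyl 3-bromo-2-iodo-4-[2,4-bis(methoxymethoxy)phenyl]benzoate; 10 1-ethynyl-4-(methoxymethoxy)benzene
Product: 11 methyl 3-bromo-4-[2,4-bis(methoxymethoxy)phenyl]-2-{[4-(methoxymethoxy)phenyl]ethynyl}benzoate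
Conditions: PdCl2(PPh3)2 (cat.), CuI (cat.), Et3N, THF, 50 °C
Reagents that add atoms: none
Why: Sonogashira coupling, in which the C–I bond, activated by the ortho ester, should react in preference to the doubly flanked C–Br bond.

Step 6
Reactants: 11 methyl 3-bromo-4-[2,4-bis(methoxymethoxy)phenyl]-2-{[4-(methoxymethoxy)phenyl]ethynyl}benzoate
Product: 12 (3-bromo-4-[2,4-bis(methoxymethoxy)phenyl]-2-{[4-(methoxymethoxy)phenyl]ethynyl}phenyl)methanol
Conditions: i-Bu2AlH, CH2Cl2, −78 to 0 °C; aq. potassium sodium tartrate
Reagents that add atoms: none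
Why: Hydride reduction of the ester to the primary alcohol, which leaves the aryl bromide, the diarylalkyne and the acetals untouched at low temperature.

Step 7
Reactants: 12 (3-bromo-4-[2,4-bis(methoxymethoxy)phenyl]-2-{[4-(methoxymethoxy)phenyl]ethynyl}phenyl)methanol
Product: 13 ArC–Br, the tert-butyldimethylsilyl ether of 12
Conditions: TBSCl, imidazole, CH2Cl2, rt
Reagents that add atoms: tert-butyldimethylsilyl chloride (TBSCl), CC(C)(C)[Si](C)(C)Cl
Why: Standard silylation of the primary alcohol masks the only acidic proton before the organolithium steps with a group that falls in the final acid step.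

Step 8
Reactants: 14 coumalic acid (2-oxo-2H-pyran-5-carboxylic acid)
Product: 15 coumalyl chloride (2-oxo-2H-pyran-5-carbonyl chloride)
Conditions: SOCl2, DMF (cat.), reflux
Reagents that add atoms: thionyl chloride, O=S(Cl)Cl
Why: Acid chloride formation under acidic, non-nucleophilic conditions to which the pyrone ring is inert.

Step 9
Reactants: 13 ArC–Br; 15 coumalyl chloride
Product: 18 ArC 2-oxo-2H-pyran-5-yl ketone (5-aroyl-2-pyrone), via aryllithium 16 (not isolated), via arylzinc chloride 17 (not isolated)
Conditions: 13, n-BuLi, THF, −78 °C; ZnCl2, −78 to 0 °C; 15, Pd(PPh3)4 (cat.), 0 °C to rt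
Reagents that add atoms: none
Why: Bromine–lithium exchange, prompt transmetalation and Negishi-type acylation, in which the acid chloride adds to zerovalent palladium far faster than the soft arylzinc can attack the pyrone ring or the product ketone, so a single acyl transfer is expected.

Step 10
Reactants: 19 acetic acid
Product: 21 1,1-bis(tert-butyldimethylsilyloxy)ethene, via dilithium enediolate 20 (not isolated)
Conditions: LiN(i-Pr)2 (2.2 equiv), THF–DMPU, −78 to 0 °C; TBSCl (2.2 equiv), 0 °C to rt
Reagents that add atoms: tert-butyldimethylsilyl chloride (TBSCl), CC(C)(C)[Si](C)(C)Cl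
Why: Double deprotonation of acetic acid and O-silylation of both hard oxygen centres in a polar medium (enolate O-silylation) should give the ketene bis(silyl) acetal.

Step 11
Reactants: 18 ArC 2-oxo-2H-pyran-5-yl ketone; 21 1,1-bis(tert-butyldimethylsilyloxy)ethene
Product: 24 ArC 4-(tert-butyldimethylsilyloxy)phenyl ketone, via bicyclic lactone adduct 22 (not isolated), via bis(silyloxy)cyclohexadiene 23 (not isolated)
Conditions: 21 (excess), toluene, 110 °C, sealed tube
Reagents that add atoms: none
Why: The nucleophilic CH2 carbon of 21 bonds to pyrone C6, which is at once the β-carbon of the aroyl enone and the δ-carbon of the lactone dienoate, and the acetal carbon bonds to pyrone C3 in an asynchronous inverse-electron-demand Diels–Alder reaction giving bridged lactone 22; at 110 °C 22 loses CO2 by retro-Diels–Alder reaction and diene 23 aromatises by 1,2-elimination of silanol. The closest known reaction type is the cycloaddition of methyl coumalate and other 2-pyrones bearing an acceptor at C5 or C3 with ketene dialkyl acetals, which delivers alkoxybenzoates after loss of CO2 and alcohol. Ring A is closed by an intermolecular (4+2) cycloaddition of pyrone C3–C6 with the two carbons of 21, and the lactone bridge is a temporary ring that needs no separate opening step. The two bridgehead stereocentres of 22 are fixed relative to each other by the bicycle, form as a racemate and vanish on aromatisation, so no stereocontrol is needed. The step needs regioselectivity (oxygen para to the ketone), secured by the matched polarisation of C6 and the CH2 terminus and by the bulky acetal end meeting the remote, unhindered C3, and chemoselectivity, secured because the electron-rich diarylalkyne is no partner for an electron-poor diene and is held too close to pyrone C5 to span C3 and C6. Reversible side paths such as hetero-Diels–Alder addition across the aroyl enone should drain into the product because loss of CO2 is irreversible.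

Step 12
Reactants: 24 ArC 4-(tert-butyldimethylsilyloxy)phenyl ketone; 25 1-bromo-4-(methoxymethoxy)benzene
Product: 27 ArC [4-(methoxymethoxy)phenyl][4-(tert-butyldimethylsilyloxy)phenyl]methanol (racemic), via aryllithium 26 (not isolated)
Conditions: 25, n-BuLi, THF, −78 °C; 24, −78 to 0 °C; H2O
Reagents that add atoms: none
Why: 1,2-Addition of an aryllithium to a non-enolisable diaryl ketone; the new carbinol stereocentre forms as a racemate and is erased in step 13, and a cold quench should prevent addition of the alkoxide to the ortho alkyne.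

Step 13
Reactants: 27 ArC [4-(methoxymethoxy)phenyl][4-(tert-butyldimethylsilyloxy)phenyl]methanol
Product: 29 selaginellin F, via deprotected carbinol 28 (not isolated)
Conditions: aq. HCl (cat.), THF, 40 °C; neutral work-up
Reagents that add atoms: none
Why: Acid hydrolysis of the four acetals and two silyl ethers, then ionisation of the bis(4-hydroxyphenyl)carbinol to a delocalised trityl cation that loses a phenolic proton (fuchsone-type dehydration); rings A and B are then proton tautomers of one compound, so ring A can be drawn as the dienone.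

Compound list
1 | 4-bromoresorcinol | Oc1ccc(Br)c(O)c1 | starting material
2 | 1-bromo-2,4-bis(methoxymethoxy)benzene | COCOc1ccc(Br)c(OCOC)c1 | intermediate
3 | methyl 3-bromo-4-iodobenzoate | COC(=O)c1ccc(I)c(Br)c1 | starting material
4 | [2,4-bis(methoxymethoxy)phenyl]lithium | [Li]c1ccc(OCOC)cc1OCOC | intermediate
5 | [2,4-bis(methoxymethoxy)phenyl]zinc chloride | Cl[Zn]c1ccc(OCOC)cc1OCOC | intermediate
6 | methyl 3-bromo-4-[2,4-bis(methoxymethoxy)phenyl]benzoate | COC(=O)c1ccc(-c2ccc(OCOC)cc2OCOC)c(Br)c1 | intermediate
7 | 2-magnesiated 6 (arylmagnesium chloride between ester and bromine) | COC(=O)c1ccc(-c2ccc(OCOC)cc2OCOC)c(Br)c1[Mg]Cl | intermediate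
8 | methyl 3-bromo-2-iodo-4-[2,4-bis(methoxymethoxy)phenyl]benzoate | COC(=O)c1ccc(-c2ccc(OCOC)cc2OCOC)c(Br)c1I | intermediate
9 | 4-ethynylphenol | C#Cc1ccc(O)cc1 | starting material
10 | 1-ethynyl-4-(methoxymethoxy)benzene | C#Cc1ccc(OCOC)cc1 | intermediate
11 | methyl 3-bromo-4-[2,4-bis(methoxymethoxy)phenyl]-2-{[4-(methoxymethoxy)phenyl]ethynyl}benzoate | COC(=O)c1ccc(-c2ccc(OCOC)cc2OCOC)c(Br)c1C#Cc1ccc(OCOC)cc1 | intermediate
12 | (3-bromo-4-[2,4-bis(methoxymethoxy)phenyl]-2-{[4-(methoxymethoxy)phenyl]ethynyl}phenyl)methanol | OCc1ccc(-c2ccc(OCOC)cc2OCOC)c(Br)c1C#Cc1ccc(OCOC)cc1 | intermediate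
13 | ArC–Br, tert-butyldimethylsilyl ether of 12 | CC(C)(C)[Si](C)(C)OCc1ccc(-c2ccc(OCOC)cc2OCOC)c(Br)c1C#Cc1ccc(OCOC)cc1 | intermediate
14 | coumalic acid | OC(=O)C1=COC(=O)C=C1 | starting material
15 | coumalyl chloride | O=C(Cl)C1=COC(=O)C=C1 | intermediate
16 | ArC–Li | CC(C)(C)[Si](C)(C)OCc1ccc(-c2ccc(OCOC)cc2OCOC)c([Li])c1C#Cc1ccc(OCOC)cc1 | intermediate
17 | ArC–ZnCl | CC(C)(C)[Si](C)(C)OCc1ccc(-c2ccc(OCOC)cc2OCOC)c([Zn]Cl)c1C#Cc1ccc(OCOC)cc1 | intermediate
18 | ArC 2-oxo-2H-pyran-5-yl ketone | CC(C)(C)[Si](C)(C)OCc1ccc(-c2ccc(OCOC)cc2OCOC)c(C(=O)C2=COC(=O)C=C2)c1C#Cc1ccc(OCOC)cc1 | intermediate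
19 | acetic acid | CC(=O)O | starting material
20 | dilithium ethene-1,1-diolate | C=C(O[Li])O[Li] | intermediate
21 | 1,1-bis(tert-butyldimethylsilyloxy)ethene | C=C(O[Si](C)(C)C(C)(C)C)O[Si](C)(C)C(C)(C)C | intermediate
22 | 6-(ArC-carbonyl)-8,8-bis(tert-butyldimethylsilyloxy)-2-oxabicyclo[2.2.2]oct-5-en-3-one (racemic, one enantiomer drawn) | O=C1O[C@@H]2CC(O[Si](C)(C)C(C)(C)C)(O[Si](C)(C)C(C)(C)C)[C@H]1C=C2C(=O)c1c(-c2ccc(OCOC)cc2OCOC)ccc(CO[Si](C)(C)C(C)(C)C)c1C#Cc1ccc(OCOC)cc1 | intermediate
23 | ArC 4,4-bis(tert-butyldimethylsilyloxy)cyclohexa-1,5-dien-1-yl ketone | O=C(C1=CCC(O[Si](C)(C)C(C)(C)C)(O[Si](C)(C)C(C)(C)C)C=C1)c1c(-c2ccc(OCOC)cc2OCOC)ccc(CO[Si](C)(C)C(C)(C)C)c1C#Cc1ccc(OCOC)cc1 | intermediate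
24 | ArC 4-(tert-butyldimethylsilyloxy)phenyl ketone | O=C(c1ccc(O[Si](C)(C)C(C)(C)C)cc1)c1c(-c2ccc(OCOC)cc2OCOC)ccc(CO[Si](C)(C)C(C)(C)C)c1C#Cc1ccc(OCOC)cc1 | intermediate
25 | 1-bromo-4-(methoxymethoxy)benzene | COCOc1ccc(Br)cc1 | starting material
26 | [4-(methoxymethoxy)phenyl]lithium | [Li]c1ccc(OCOC)cc1 | intermediate
27 | ArC [4-(methoxymethoxy)phenyl][4-(tert-butyldimethylsilyloxy)phenyl]methanol (racemic) | OC(c1ccc(OCOC)cc1)(c1ccc(O[Si](C)(C)C(C)(C)C)cc1)c1c(-c2ccc(OCOC)cc2OCOC)ccc(CO[Si](C)(C)C(C)(C)C)c1C#Cc1ccc(OCOC)cc1 | intermediate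
28 | fully deprotected bis(4-hydroxyphenyl)carbinol | OC(c1ccc(O)cc1)(c1ccc(O)cc1)c1c(-c2ccc(O)cc2O)ccc(CO)c1C#Cc1ccc(O)cc1 | intermediate
29 | selaginellin F | O=C1C=CC(=C(c2ccc(O)cc2)c2c(-c3ccc(O)cc3O)ccc(CO)c2C#Cc2ccc(O)cc2)C=C1 | target

Total step count: 13. Longest linear sequence: 10 steps (1, 2, 3, 5, 6, 7, 9, 11, 12, 13).

Steps most likely to fail

Step 11. Three processes may defeat the cycloaddition:
- After the first bond forms, silyl transfer to a pyrone oxygen (a Mukaiyama–Michael-type path) may outrun ring closure.
- Thermal O-to-C silyl migration may consume the ketene acetal.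
- The two ortho substituents of ring C shield the pyrone faces and may slow the reaction.

The fallback removes the silyl-transfer path altogether. It sets out from 18, which is heated with commercial 1,1-dimethoxyethene (toluene, 110 °C) in the established pyrone/ketene dialkyl acetal reaction to give ArC 4-methoxyphenyl ketone F1. The methyl ether, activated by the para carbonyl group, is cleaved by NaSEt (DMF, 100 °C) to ArC 4-hydroxyphenyl ketone F2. Silylation with excess TBSCl and imidazole also restores any benzylic silyl ether that was lost, and the route is rejoined at 24.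

Step 9. Transmetalation of the doubly ortho-substituted arylzinc to acylpalladium may be slow. That would leave time for hydrolysis or decarbonylation of the acyl partner and for conjugate attack on the pyrone. The fallback replaces cross-coupling by carbonyl addition and oxidation. It sets out from 15, which is reduced with LiAlH(O-t-Bu)3 (THF, −78 °C) to 2-oxo-2H-pyran-5-carbaldehyde F3. Aryllithium 16, made from 13 as before, is added to the small and highly reactive aldehyde at −78 °C to give ArC(2-oxo-2H-pyran-5-yl)methanol F4. Dess–Martin oxidation rejoins the route at 18.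

Step 12. Ring D and the alkyne block both faces of the carbonyl group. The addition may therefore stall, and attack of the aryllithium at silicon may strip the aryl silyl ether, leaving an unreactive phenoxide. The fallback changes from carbonyl addition to cationic arylation followed by oxidation. It sets out from 24, which the small hydride of NaBH4 (THF–MeOH) reduces to ArC[4-(tert-butyldimethylsilyloxy)phenyl]methanol F5. This benzhydrol is ionised with CF3CO2H in the presence of excess phenol (Friedel–Crafts benzhydrylation para to the hydroxyl group). Aqueous HCl then strips the remaining acetals and silyl ethers to give the leuco triarylmethane F6. Oxidation of this 4,4'-dihydroxytriarylmethane with one equivalent of DDQ (dioxane, rt) rejoins the route at 29.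

Further compounds
F1 | step 11 | ArC 4-methoxyphenyl ketone | O=C(c1ccc(OC)cc1)c1c(-c2ccc(OCOC)cc2OCOC)ccc(CO[Si](C)(C)C(C)(C)C)c1C#Cc1ccc(OCOC)cc1
F2 | step 11 | ArC 4-hydroxyphenyl ketone | O=C(c1ccc(O)cc1)c1c(-c2ccc(OCOC)cc2OCOC)ccc(CO[Si](C)(C)C(C)(C)C)c1C#Cc1ccc(OCOC)cc1
F3 | step 9 | 2-oxo-2H-pyran-5-carbaldehyde | O=CC1=COC(=O)C=C1
F4 | step 9 | ArC(2-oxo-2H-pyran-5-yl)methanol (racemic) | OC(C1=COC(=O)C=C1)c1c(-c2ccc(OCOC)cc2OCOC)ccc(CO[Si](C)(C)C(C)(C)C)c1C#Cc1ccc(OCOC)cc1
F5 | step 12 | ArC[4-(tert-butyldimethylsilyloxy)phenyl]methanol (racemic) | OC(c1ccc(O[Si](C)(C)C(C)(C)C)cc1)c1c(-c2ccc(OCOC)cc2OCOC)ccc(CO[Si](C)(C)C(C)(C)C)c1C#Cc1ccc(OCOC)cc1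
F6 | step 12 | leuco triarylmethane (dihydro form of the target) | OCc1ccc(-c2ccc(O)cc2O)c(C(c2ccc(O)cc2)c2ccc(O)cc2)c1C#Cc1ccc(O)cc1
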